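**Strategy.** The route rests on disconnecting C4–C4a of the cis-decahydroquinoline. C4 is a bare methylene linking C3 to the fusion carbon C4a, and C5 bears its hydrogen on the same face as H4a; a primary C4 radical can therefore close the piperidine (ring A) by 6-exo attack on a C4a=C5 cyclohexene and, after hydrogen transfer to C5, set C4a and C5 in one operation, with C2, C3 and C8a already in place. The precursor is an N-Boc (1R)-3-alkylcyclohex-2-enylamine whose nitrogen carries a (2S,3S)-3-hydroxy-4-iodobutan-2-yl arm; it is assembled by palladium-catalysed allylic amination of a cyclohexenyl carbonate with a glyceraldehyde-derived amine.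

Key step: step 13

Remarks on the chemistry:
- Ring positions use decahydroquinoline numbering (ring A = N1, C2, C3, C4, C4a, C8a; ring B = the carbocycle). TBS = tert-butyldimethylsilyl, Boc = tert-butoxycarbonyl.
- The carbon that is C3 (R) in the bicycle is labelled S in the dioxolane, the diol and the iodohydrin, because CH2O or CH2I outranks the nitrogen-bearing carbon there; no inversion is involved.
- The C3 oxygen is carried as a free hydroxyl through the ring closure. This keeps any benzylic C–H or arene away from the two radicals and makes a separate unmasking before esterification unnecessary.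
- Assumption: 4 and 9 are taken as purchased, 9 being distilled just before use.

**Step 1**
Reactants: 1 (R)-2-propyloxirane
Product: 2 (4R)-oct-7-en-4-ol
Conditions: allylMgBr, CuI (10 mol%), THF, −40 → 0 °C; aq. NH4Cl
Reagents that add atoms: allylmagnesium bromide, C=CC[Mg]Br
Why: Copper-catalysed Grignard opening of a terminal epoxide (SN2) occurs at the unhindered CH2, so the carbinol carbon is not touched and stays R.

**Step 2**
Reactants: 2 (4R)-oct-7-en-4-ol
Product: 3 tert-butyl(dimethyl){[(4R)-oct-7-en-4-yl]oxy}silane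
Conditions: TBSCl, imidazole, DMF, rt
Reagents that add atoms: tert-butyldimethylsilyl chloride, CC(C)(C)[Si](C)(C)Cl
Why: Imidazole-promoted silyl ether formation on a secondary alcohol does not involve the stereocentre.

**Step 3**
Reactants: 3 tert-butyl(dimethyl){[(4R)-oct-7-en-4-yl]oxy}silane; 4 3-bromocyclohex-2-en-1-one
Product: 6 3-[(5R)-5-(TBSO)octyl]cyclohex-2-en-1-one, via B-alkyl-9-BBN borane 5 (not isolated)
Conditions: 9-BBN, THF, rt; then 4, PdCl2(dppf) (3 mol%), K3PO4 (3 M aq.), DMF, 50 °C
Reagents that add atoms: none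
Why: Anti-Markovnikov hydroboration of the terminal alkene followed by B-alkyl Suzuki–Miyaura coupling with the β-bromoenone, whose C–Br bond adds readily to zerovalent palladium, joins the chain to the ring without forming a stereocentre.

**Step 4**
Reactants: 6 3-[(5R)-5-(TBSO)octyl]cyclohex-2-en-1-one
Product: 7 (1R)-3-[(5R)-5-(TBSO)octyl]cyclohex-2-en-1-ol
Conditions: (S)-2-methyl-CBS-oxazaborolidine (20 mol%), catecholborane, toluene, −78 °C
Reagents that add atoms: none
Why: In this Corey–Bakshi–Shibata reduction the C=C flank of the enone acts as the large group, so the (S)-oxazaborolidine should deliver hydride 1,2 to the face that gives the (1R)-allylic alcohol (the future C8a).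

**Step 5**
Reactants: 7 (1R)-3-[(5R)-5-(TBSO)octyl]cyclohex-2-en-1-ol
Product: 8 methyl (1R)-3-[(5R)-5-(TBSO)octyl]cyclohex-2-en-1-yl carbonate
Conditions: ClCO2Me, pyridine, DMAP (cat.), CH2Cl2, 0 °C
Reagents that add atoms: methyl chloroformate, COC(=O)Cl
Why: O-acylation with a chloroformate (carbonate formation) leaves the C1–O bond intact, so C1 stays R.

**Step 6**
Reactants: 9 (4R)-2,2-dimethyl-1,3-dioxolane-4-carbaldehyde; 10 2-methylpropane-2-sulfinamide (the antipode that furnishes the S amine carbon in step 7)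
Product: 11 (E)-N-{[(4S)-2,2-dimethyl-1,3-dioxolan-4-yl]methylidene}-2-methylpropane-2-sulfinamide
Conditions: CuSO4 (anhydrous), CH2Cl2, rt
Reagents that add atoms: none
Why: Dehydrative condensation of an aldehyde with tert-butanesulfinamide gives the E-sulfinimine under conditions mild enough to leave the α-alkoxy centre unchanged.

**Step 7**
Reactants: 11 (E)-N-{[(4S)-2,2-dimethyl-1,3-dioxolan-4-yl]methylidene}-2-methylpropane-2-sulfinamide
Product: 12 N-{(1S)-1-[(4S)-2,2-dimethyl-1,3-dioxolan-4-yl]ethyl}-2-methylpropane-2-sulfinamide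
Conditions: MeMgBr (3 M in Et2O), CH2Cl2, −78 → −40 °C; aq. NH4Cl
Reagents that add atoms: methylmagnesium bromide, C[Mg]Br
Why: Grignard 1,2-addition to an N-sulfinyl aldimine in a non-coordinating solvent runs through a six-membered magnesium-bridged chair that delivers methyl to the face syn to the sulfinyl oxygen, which for the chosen sulfur configuration gives the S amine carbon (C2 of the target) and agrees with the inherent 1,2-induction of the dioxolane centre.

**Step 8**
Reactants: 12 N-{(1S)-1-[(4S)-2,2-dimethyl-1,3-dioxolan-4-yl]ethyl}-2-methylpropane-2-sulfinamide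
Product: 13 (1S)-1-[(4S)-2,2-dimethyl-1,3-dioxolan-4-yl]ethan-1-amine hydrochloride
Conditions: HCl (4 M in dioxane, 2.1 equiv), Et2O, 0 °C; filter
Reagents that add atoms: hydrogen chloride, Cl
Why: Acidolysis of the S–N bond by anhydrous HCl precipitates the amine hydrochloride, and the absence of water or alcohol should spare the acetonide.

**Step 9**
Reactants: 8 methyl (1R)-3-[(5R)-5-(TBSO)octyl]cyclohex-2-en-1-yl carbonate; 13 (1S)-1-[(4S)-2,2-dimethyl-1,3-dioxolan-4-yl]ethan-1-amine hydrochloride
Product: 14 (1R)-N-{(1S)-1-[(4S)-2,2-dimethyl-1,3-dioxolan-4-yl]ethyl}-3-[(5R)-5-(TBSO)octyl]cyclohex-2-en-1-amine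
Conditions: Pd(PPh3)4 (5 mol%), Et3N, THF, 40 °C
Reagents that add atoms: none
Why: In this Tsuji–Trost allylic amination, ionisation with inversion and attack of the amine anti to palladium at the unsubstituted allyl terminus give net retention, so C1 (C8a) stays R, and a cyclic π-allyl cannot change face by π–σ–π isomerisation.

**Step 10**
Reactants: 14 (1R)-N-{(1S)-1-[(4S)-2,2-dimethyl-1,3-dioxolan-4-yl]ethyl}-3-[(5R)-5-(TBSO)octyl]cyclohex-2-en-1-amine
Product: 15 tert-butyl N-{(1S)-1-[(4S)-2,2-dimethyl-1,3-dioxolan-4-yl]ethyl}-N-{(1R)-3-[(5R)-5-(TBSO)octyl]cyclohex-2-en-1-yl}carbamate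
Conditions: Boc2O (3 equiv), DMAP (cat.), Et3N, MeCN, 50 °C
Reagents that add atoms: di-tert-butyl dicarbonate, CC(C)(C)OC(=O)OC(=O)OC(C)(C)C
Why: DMAP-catalysed N-acylation (carbamate formation), heated because the nitrogen is flanked by two secondary carbons, touches no stereocentre and no free hydroxyl is present to compete.

**Step 11**
Reactants: 15 tert-butyl N-{(1S)-1-[(4S)-2,2-dimethyl-1,3-dioxolan-4-yl]ethyl}-N-{(1R)-3-[(5R)-5-(TBSO)octyl]cyclohex-2-en-1-yl}carbamate
Product: 16 tert-butyl N-[(2S,3S)-3,4-dihydroxybutan-2-yl]-N-{(1R)-3-[(5R)-5-(TBSO)octyl]cyclohex-2-en-1-yl}carbamate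
Conditions: AcOH/H2O (4:1), rt → 40 °C
Reagents that add atoms: none
Why: Acid-catalysed hydrolysis of a terminal isopropylidene acetal in aqueous acetic acid is faster than cleavage of the secondary silyl ether or the carbamate.

**Step 12**
Reactants: 16 tert-butyl N-[(2S,3S)-3,4-dihydroxybutan-2-yl]-N-{(1R)-3-[(5R)-5-(TBSO)octyl]cyclohex-2-en-1-yl}carbamate
Product: 17 tert-butyl N-[(2S,3S)-3-hydroxy-4-iodobutan-2-yl]-N-{(1R)-3-[(5R)-5-(TBSO)octyl]cyclohex-2-en-1-yl}carbamate
Conditions: PPh3, imidazole, I2 (1.1 equiv, added last in portions), CH2Cl2, 0 °C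
Reagents that add atoms: iodine, II
Why: In this Garegg–Samuelsson (Appel-type) iodination the primary alkoxyphosphonium forms and is displaced by iodide much faster than the secondary one, and adding iodine to the phosphine keeps free iodine away from the ring alkene, so C3 is untouched.

**Step 13**
Reactants: 17 tert-butyl N-[(2S,3S)-3-hydroxy-4-iodobutan-2-yl]-N-{(1R)-3-[(5R)-5-(TBSO)octyl]cyclohex-2-en-1-yl}carbamate
Product: 18 tert-butyl (2S,3R,4aS,5S,8aR)-3-hydroxy-2-methyl-5-[(5R)-5-(TBSO)octyl]octahydroquinoline-1(2H)-carboxylate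
Conditions: (Me3Si)3SiH (1.3 equiv) and AIBN (0.2 equiv) by syringe pump over 4 h, toluene (0.01 M in 17), 80 °C
Reagents that add atoms: none
Why: The silyl radical abstracts iodine to give the primary C4 radical, which adds to C4a of the ring alkene and leaves a tertiary C5 radical that takes hydrogen from the silane; the closest known reaction type is the tin- or silane-mediated 6-exo-trig cyclisation of alkyl radicals onto cycloalkenes with diastereoselective hydrogen-atom transfer. Ring A closes in the 6-exo-trig mode, attack at the unsubstituted alkene carbon C4a being preferred over 7-endo attack at the fully substituted C5. C4a is controlled by C8a, because the three-atom arm on nitrogen can reach C4a through a chair-like approach only on the face that nitrogen occupies, so the fusion is cis. C5 is controlled by the folded cis-bicycle, in which allylic 1,3-strain from the carbamate holds C8 axial on ring A and the C4–C4a bond axial on ring B, so the silane approaches C5 axially from the convex face and places H5 cis to H4a. The step needs ring closure to outrun direct reduction and a 1,5-hydrogen shift from C8a–H, which a slow hydrogen donor kept at low concentration, the tertiary product radical and the carbamate-enforced proximity of C4 and C4a should secure. The free C3 hydroxyl is inert to carbon radicals.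

**Step 14**
Reactants: 19 (2E)-hex-2-enal; 20 malonic acid
Product: 22 (2E,4E)-octa-2,4-dienoic acid, via hexenylidenemalonic acid 21 (not isolated)
Conditions: pyridine, piperidine (cat.), 90 °C
Reagents that add atoms: none
Why: Doebner–Knoevenagel condensation with in situ decarboxylation gives the thermodynamically preferred E geometry at the new C2=C3 bond while the existing E alkene is retained.

**Step 15**
Reactants: 18 tert-butyl (2S,3R,4aS,5S,8aR)-3-hydroxy-2-methyl-5-[(5R)-5-(TBSO)octyl]octahydroquinoline-1(2H)-carboxylate; 22 (2E,4E)-octa-2,4-dienoic acid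
Product: 24 tert-butyl (2S,3R,4aS,5S,8aR)-2-methyl-3-{[(2E,4E)-octa-2,4-dienoyl]oxy}-5-[(5R)-5-(TBSO)octyl]octahydroquinoline-1(2H)-carboxylate, via mixed trichlorobenzoic anhydride 23 (not isolated)
Conditions: 22, 2,4,6-Cl3C6H2COCl, Et3N, THF, rt; then 18, DMAP, toluene, rt
Reagents that add atoms: none
Why: Yamaguchi esterification through the mixed anhydride and DMAP acyl transfer suits the hindered axial secondary alcohol, and since the C3–O bond is not broken the configuration is retained.

**Step 16**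
Reactants: 24 tert-butyl (2S,3R,4aS,5S,8aR)-2-methyl-3-{[(2E,4E)-octa-2,4-dienoyl]oxy}-5-[(5R)-5-(TBSO)octyl]octahydroquinoline-1(2H)-carboxylate
Product: 25 lepadin H, (2S,3R,4aS,5S,8aR)-5-[(5R)-5-hydroxyoctyl]-2-methyldecahydroquinolin-3-yl (2E,4E)-octa-2,4-dienoate
Conditions: TFA/H2O (9:1), 0 °C → rt; aq. NaHCO3
Reagents that add atoms: none
Why: Acidolysis removes the tert-butyl carbamate (loss of isobutene and CO2) and hydrolyses the secondary silyl ether in one operation, while the protonated amine cannot attack the neighbouring ester and any trifluoroacetate on the side-chain hydroxyl falls off in the bicarbonate work-up.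

**Compound list**
1 | (R)-2-propyloxirane | CCC[C@@H]1CO1 | starting material
2 | (4R)-oct-7-en-4-ol | C=CCC[C@H](O)CCC | intermediate
3 | tert-butyl(dimethyl){[(4R)-oct-7-en-4-yl]oxy}silane | C=CCC[C@H](O[Si](C)(C)C(C)(C)C)CCC | intermediate
4 | 3-bromocyclohex-2-en-1-one | O=C1C=C(Br)CCC1 | starting material
5 | 9-[(5R)-5-(TBSO)octyl]-9-borabicyclo[3.3.1]nonane | B1(CCCC[C@H](O[Si](C)(C)C(C)(C)C)CCC)C2CCCC1CCC2 | intermediate (not isolated)
6 | 3-[(5R)-5-(TBSO)octyl]cyclohex-2-en-1-one | O=C1C=C(CCCC[C@H](O[Si](C)(C)C(C)(C)C)CCC)CCC1 | intermediate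
7 | (1R)-3-[(5R)-5-(TBSO)octyl]cyclohex-2-en-1-ol | O[C@H]1C=C(CCCC[C@H](O[Si](C)(C)C(C)(C)C)CCC)CCC1 | intermediate
8 | methyl (1R)-3-[(5R)-5-(TBSO)octyl]cyclohex-2-en-1-yl carbonate | COC(=O)O[C@H]1C=C(CCCC[C@H](O[Si](C)(C)C(C)(C)C)CCC)CCC1 | intermediate
9 | (4R)-2,2-dimethyl-1,3-dioxolane-4-carbaldehyde | O=C[C@H]1COC(C)(C)O1 | starting material
10 | 2-methylpropane-2-sulfinamide (one enantiomer; sulfur drawn without its configuration in 10–12) | CC(C)(C)S(=O)N | starting material
11 | (E)-N-{[(4S)-2,2-dimethyl-1,3-dioxolan-4-yl]methylidene}-2-methylpropane-2-sulfinamide | CC(C)(C)S(=O)/N=C/[C@H]1COC(C)(C)O1 | intermediate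
12 | N-{(1S)-1-[(4S)-2,2-dimethyl-1,3-dioxolan-4-yl]ethyl}-2-methylpropane-2-sulfinamide | CC(C)(C)S(=O)N[C@@H](C)[C@H]1COC(C)(C)O1 | intermediate
13 | (1S)-1-[(4S)-2,2-dimethyl-1,3-dioxolan-4-yl]ethan-1-amine hydrochloride | C[C@H](N)[C@H]1COC(C)(C)O1.Cl | intermediate
14 | (1R)-N-{(1S)-1-[(4S)-2,2-dimethyl-1,3-dioxolan-4-yl]ethyl}-3-[(5R)-5-(TBSO)octyl]cyclohex-2-en-1-amine | C[C@H](N[C@H]1C=C(CCCC[C@H](O[Si](C)(C)C(C)(C)C)CCC)CCC1)[C@H]1COC(C)(C)O1 | intermediate
15 | tert-butyl N-{(1S)-1-[(4S)-2,2-dimethyl-1,3-dioxolan-4-yl]ethyl}-N-{(1R)-3-[(5R)-5-(TBSO)octyl]cyclohex-2-en-1-yl}carbamate | C[C@H](N(C(=O)OC(C)(C)C)[C@H]1C=C(CCCC[C@H](O[Si](C)(C)C(C)(C)C)CCC)CCC1)[C@H]1COC(C)(C)O1 | intermediate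
16 | tert-butyl N-[(2S,3S)-3,4-dihydroxybutan-2-yl]-N-{(1R)-3-[(5R)-5-(TBSO)octyl]cyclohex-2-en-1-yl}carbamate | C[C@H](N(C(=O)OC(C)(C)C)[C@H]1C=C(CCCC[C@H](O[Si](C)(C)C(C)(C)C)CCC)CCC1)[C@H](O)CO | intermediate
17 | tert-butyl N-[(2S,3S)-3-hydroxy-4-iodobutan-2-yl]-N-{(1R)-3-[(5R)-5-(TBSO)octyl]cyclohex-2-en-1-yl}carbamate | C[C@H](N(C(=O)OC(C)(C)C)[C@H]1C=C(CCCC[C@H](O[Si](C)(C)C(C)(C)C)CCC)CCC1)[C@H](O)CI | intermediate
18 | tert-butyl (2S,3R,4aS,5S,8aR)-3-hydroxy-2-methyl-5-[(5R)-5-(TBSO)octyl]octahydroquinoline-1(2H)-carboxylate | O[C@@H]1C[C@H]2[C@@H](CCCC[C@H](O[Si](C)(C)C(C)(C)C)CCC)CCC[C@H]2N(C(=O)OC(C)(C)C)[C@H]1C | intermediate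
19 | (2E)-hex-2-enal | CCC/C=C/C=O | starting material
20 | malonic acid | OC(=O)CC(=O)O | starting material
21 | 2-[(2E)-hex-2-en-1-ylidene]propanedioic acid | CCC/C=C/C=C(C(=O)O)C(=O)O | intermediate (not isolated)
22 | (2E,4E)-octa-2,4-dienoic acid | CCC/C=C/C=C/C(=O)O | intermediate
23 | (2E,4E)-octa-2,4-dienoic 2,4,6-trichlorobenzoic anhydride | CCC/C=C/C=C/C(=O)OC(=O)c1c(Cl)cc(Cl)cc1Cl | intermediate (not isolated)
24 | tert-butyl (2S,3R,4aS,5S,8aR)-2-methyl-3-{[(2E,4E)-octa-2,4-dienoyl]oxy}-5-[(5R)-5-(TBSO)octyl]octahydroquinoline-1(2H)-carboxylate | CCC/C=C/C=C/C(=O)O[C@@H]1C[C@H]2[C@@H](CCCC[C@H](O[Si](C)(C)C(C)(C)C)CCC)CCC[C@H]2N(C(=O)OC(C)(C)C)[C@H]1C | intermediate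
25 | lepadin H | CCC/C=C/C=C/C(=O)O[C@@H]1C[C@H]2[C@@H](CCCC[C@H](O)CCC)CCC[C@H]2N[C@H]1C | target

**Step count.** Total: 16 steps. Longest linear sequence: 12 steps (1–5, 9–13, 15, 16).

**Steps most likely to fail**

Step 13. Hydrogen may reach the primary C4 radical (from the silane or by a 1,5-shift from C8a–H) before the ring closes, or hydrogen delivery to the C5 radical may discriminate poorly between the two faces. The fallback sets out from 17 and separates ring closure from the setting of C5. The ring would be closed without a hydrogen donor by a cobaloxime-catalysed Heck-type cyclisation of the alkyl iodide under visible light (Ph3SnCo(dmgH)2(py), iPr2NEt, MeCN, blue light, rt), in which the C5 radical is captured by cobalt and released by β-hydride loss. This should give the ring-B alkene tert-butyl (2S,3R,4aS,8aR)-3-hydroxy-2-methyl-5-[(5R)-5-(TBSO)octyl]-3,4,4a,7,8,8a-hexahydroquinoline-1(2H)-carboxylate F1. Heterogeneous hydrogenation (H2, PtO2, EtOAc) from the convex face should then place H5 cis to H4a and bring the route back at 18.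

Step 9. The α-branched amine may attack the π-allyl complex slowly, which would allow diene formation by β-hydride elimination or erosion of the C8a configuration by exchange between palladium centres. The fallback sets out from 6 and 13 and forms the C8a–N bond by SN2 inversion instead. Enone 6 would be reduced with the enantiomeric (R)-2-methyl-CBS-oxazaborolidine and catecholborane to (1S)-3-[(5R)-5-(TBSO)octyl]cyclohex-2-en-1-ol F2. Amine salt 13 would be converted with 2-nitrobenzenesulfonyl chloride and Et3N into N-{(1S)-1-[(4S)-2,2-dimethyl-1,3-dioxolan-4-yl]ethyl}-2-nitrobenzenesulfonamide F3. A Fukuyama–Mitsunobu coupling (PBu3, 1,1'-(azodicarbonyl)dipiperidine, toluene) should join the two with inversion to N-{(1S)-1-[(4S)-2,2-dimethyl-1,3-dioxolan-4-yl]ethyl}-N-{(1R)-3-[(5R)-5-(TBSO)octyl]cyclohex-2-en-1-yl}-2-nitrobenzenesulfonamide F4. Thiolate cleavage (PhSH, K2CO3, MeCN) returns the route at 14.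

Step 7. A transition state chelated through the α-alkoxy oxygen, or an open one, may compete with the magnesium-bridged chair and lower the facial selectivity at the new amine carbon. The fallback sets out from 9 and sets this centre by hydride delivery instead of carbon addition. MeMgBr addition would give 1-[(4R)-2,2-dimethyl-1,3-dioxolan-4-yl]ethan-1-ol F5 (both carbinol epimers, not separated). Dess–Martin oxidation would give 1-[(4R)-2,2-dimethyl-1,3-dioxolan-4-yl]ethan-1-one F6. This ketone would be converted into (R)-N-{(1E)-1-[(4S)-2,2-dimethyl-1,3-dioxolan-4-yl]ethylidene}-2-methylpropane-2-sulfinamide F7 by condensation with (R)-2-methylpropane-2-sulfinamide F8 (Ti(OEt)4, THF, rt, kept mild to protect the α-centre). Reduction with LiBH(s-Bu)3 (THF, −78 °C) through an open transition state should then give the S amine carbon of sulfinamide F9, whose acidolysis as in step 8 would return the route at 13; NaBH4, which reacts through the closed transition state, is the complementary reagent for the opposite face.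

**Further compounds**
F1 | step 13 | tert-butyl (2S,3R,4aS,8aR)-3-hydroxy-2-methyl-5-[(5R)-5-(TBSO)octyl]-3,4,4a,7,8,8a-hexahydroquinoline-1(2H)-carboxylate | O[C@@H]1C[C@H]2C(CCCC[C@H](O[Si](C)(C)C(C)(C)C)CCC)=CCC[C@H]2N(C(=O)OC(C)(C)C)[C@H]1C
F2 | step 9 | (1S)-3-[(5R)-5-(TBSO)octyl]cyclohex-2-en-1-ol | O[C@@H]1C=C(CCCC[C@H](O[Si](C)(C)C(C)(C)C)CCC)CCC1
F3 | step 9 | N-{(1S)-1-[(4S)-2,2-dimethyl-1,3-dioxolan-4-yl]ethyl}-2-nitrobenzenesulfonamide | C[C@H](NS(=O)(=O)c1ccccc1[N+](=O)[O-])[C@H]1COC(C)(C)O1
F4 | step 9 | N-{(1S)-1-[(4S)-2,2-dimethyl-1,3-dioxolan-4-yl]ethyl}-N-{(1R)-3-[(5R)-5-(TBSO)octyl]cyclohex-2-en-1-yl}-2-nitrobenzenesulfonamide | C[C@H](N(S(=O)(=O)c1ccccc1[N+](=O)[O-])[C@H]1C=C(CCCC[C@H](O[Si](C)(C)C(C)(C)C)CCC)CCC1)[C@H]1COC(C)(C)O1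
F5 | step 7 | 1-[(4R)-2,2-dimethyl-1,3-dioxolan-4-yl]ethan-1-ol (both carbinol epimers) | CC(O)[C@H]1COC(C)(C)O1
F6 | step 7 | 1-[(4R)-2,2-dimethyl-1,3-dioxolan-4-yl]ethan-1-one | CC(=O)[C@H]1COC(C)(C)O1
F7 | step 7 | (R)-N-{(1E)-1-[(4S)-2,2-dimethyl-1,3-dioxolan-4-yl]ethylidene}-2-methylpropane-2-sulfinamide | CC(C)(C)[S@@](=O)/N=C(\C)[C@H]1COC(C)(C)O1
F8 | step 7 | (R)-2-methylpropane-2-sulfinamide | CC(C)(C)[S@@](=O)N
F9 | step 7 | (R)-N-{(1S)-1-[(4S)-2,2-dimethyl-1,3-dioxolan-4-yl]ethyl}-2-methylpropane-2-sulfinamide | CC(C)(C)[S@@](=O)N[C@@H](C)[C@H]1COC(C)(C)O1
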